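**Retrosynthetic overview** (numbering: oxolane O1, C2 pentyl, C3 O-acyl, C4, C5; side-chain carbinol carbon C1′)
1. End game: the C1′ carbinol comes from Corey–Bakshi–Shibata reduction of a C1′ ketone, itself made by Negishi acylation of a ring C5 carboxylic acid, so the dec-9-enyl chain and its alkene arrive after all oxidations.
2. The myristate is the Baeyer–Villiger image (retention at C3) of a C3 tetradecanoyl ketone; the ester travels through the ring closure as the enolisable ketone that supplies the C3 nucleophile.
3. Key disconnection C2–C3 of the oxolane (the only ring of the target, formed once): a Me3SiOTf-triggered 1,3 O-to-C shift of a hexylidene unit inside a 1,3-dioxolan-4-one (temporary ring, built first, destroyed in the closure).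
4. Enabling feature: O1 makes C2 an acetal-level carbon next to C3, and C5 bears the exocyclic carbon C1′, which can be carried as a carboxyl group; O1–C5–C1′(=O)O is then an α-hydroxy acid that holds hexanal (C2 plus pentyl) as a cyclic α-acyloxy ether whose carboxylate leaves C2 but stays tethered at C5.
5. Chiral pool: C5, C4, C3, C1′ and the ester carbonyl carbon are the five carbons of (R)-5-oxooxolane-2-carboxylic acid (D-glutamic acid series); C5 is inherited, C2 and C3 come from the key step, C1′ from the reduction.

Key step: step 3

Remark: the dioxolanone is carried as the mixture of acetal epimers, because the acetal carbon is ionised in the key step and both epimers pass through the same ion pair.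

**Step 1**
Reactants: 1 (R)-5-oxooxolane-2-carboxylic acid; 2 1-bromotridecane
Product: 5 (R)-2-hydroxy-5-oxooctadecanoic acid, via tridecyllithium 3 (not isolated), via lithium (R)-5-oxooxolane-2-carboxylate 4 (not isolated)
Conditions: 2, Li wire (2.1 equiv), Et2O, 0 °C, gives 3; 1, LiN(SiMe3)2 (1.0 equiv), THF, −78 °C, then 3 (1.1 equiv), −78 °C; 1 M HCl
Reagents that add atoms: none
Why: An alkyllithium should add only once to a γ-lactone at −78 °C because the lithium hemiketalate survives until work-up (lactone mono-addition to a γ-hydroxy ketone), while the acid is masked as its unreactive lithium carboxylate and the stereocentre is not touched.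

**Step 2**
Reactants: 5 (R)-2-hydroxy-5-oxooctadecanoic acid; 6 hexanal
Product: 7 (5R)-5-(3-oxohexadecyl)-2-pentyl-1,3-dioxolan-4-one (both C2 epimers)
Conditions: 6 (1.5 equiv), TsOH·H2O (5 mol %), pentane, reflux, water separator
Reagents that add atoms: none
Why: Acid-catalysed acetalisation of an α-hydroxy acid with an aldehyde under azeotropic water removal should give the 1,3-dioxolan-4-one, which ties up the hydroxyl and the acid so that the open keto form rather than the lactol is carried on.

**Step 3**
Reactants: 7 (5R)-5-(3-oxohexadecyl)-2-pentyl-1,3-dioxolan-4-one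
Product: 10 (2R,4S,5S)-5-pentyl-4-tetradecanoyloxolane-2-carboxylic acid, via Z-silyl enol ether 8 (not isolated), via trimethylsilyl ester 9 (not isolated)
Conditions: i-Pr2NEt (1.1 equiv), Me3SiOTf (1.6 equiv), CH2Cl2, −78 to −40 °C; cold pH 5 phosphate buffer
Reagents that add atoms: none
Why: Mechanism: Me3SiOTf/i-Pr2NEt reversibly converts the ketone into its silyl enol ethers and silylates the lactone carbonyl of the cyclic α-acyloxy ether, which ionises by C2–O(acyl) cleavage to the (E)-oxocarbenium ion O1=C2H–C5H11 with the silyl carboxylate still attached at C1′; the ring-side Z enol ether 8 then attacks C2 and silyl transfer gives ester 9, hydrolysed to 10 on work-up. The closest known reaction types are the Mukaiyama-type substitution of α-acyloxy ethers and dioxolanone acetal carbons by silyl enol ethers, the one-pot soft enolisation–Mukaiyama addition to acetals, and the Petasis–Ferrier rearrangement, of which this is a variant whose nucleophile sits on the ring side chain. The oxolane closes in a 5-(enolexo)-endo-trig mode, with the enol double bond outside and O1=C2 inside the new ring. C2 is controlled by the E geometry of the ion (pentyl anti to C5) together with the tethered carboxylate, which must occupy the face opposite the incoming enol arm and so holds C1′ pseudo-axial, placing pentyl and C1′ trans; C3 is set kinetically by a synclinal transition state in which the Z enol oxygen lies over O1, placing the acyl group cis to pentyl. The step needs enolisation toward C3 rather than toward the tridecyl chain (only the C3 enol can close a five-membered ring and the other regioisomer should return through the reversible silylation), C2–O(acyl) rather than C2–O1 cleavage (the carboxylate is the only good nucleofuge) and no epimerisation at C3 (low temperature, limiting base, and a product that enolises preferentially on its tridecyl side).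

**Step 4**
Reactants: 10 (2R,4S,5S)-5-pentyl-4-tetradecanoyloxolane-2-carboxylic acid
Product: 11 (2R,4S,5S)-5-pentyl-4-(tetradecanoyloxy)oxolane-2-carboxylic acid
Conditions: mCPBA (2.5 equiv), CH2Cl2, 0 °C to rt, dark
Reagents that add atoms: mCPBA (3-chloroperbenzoic acid), O=C(OO)c1cccc(Cl)c1
Why: In this Baeyer–Villiger oxidation the secondary ring carbon should migrate in preference to the primary tridecyl carbon and with retention, so the cis ketone gives the cis tetradecanoate directly, and no alkene is present yet to be epoxidised.

**Step 5**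
Reactants: 11 (2R,4S,5S)-5-pentyl-4-(tetradecanoyloxy)oxolane-2-carboxylic acid; 12 9-bromonon-1-ene
Product: 15 (2S,3S,5R)-5-(dec-9-enoyl)-2-pentyloxolan-3-yl tetradecanoate, via non-8-en-1-ylzinc bromide 13 (not isolated), via acid chloride 14 (not isolated)
Conditions: 12, Zn dust, LiCl, THF, 40 °C, gives 13; 11, (COCl)2 (1.2 equiv), DMF (cat.), CH2Cl2, 0 °C to rt, evaporate, gives 14; 14 and 13 (1.3 equiv), Pd(PPh3)4 (5 mol %), THF, 0 °C to rt
Reagents that add atoms: none
Why: In this Negishi acylation the acid chloride, formed without base so that the α-alkoxy centre is not epimerised, should couple with the alkylzinc bromide under zerovalent palladium catalysis to give the ketone without touching the ester or the terminal alkene.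

**Step 6**
Reactants: 15 (2S,3S,5R)-5-(dec-9-enoyl)-2-pentyloxolan-3-yl tetradecanoate
Product: 16 (2S,3S,5R)-5-[(1R)-1-hydroxydec-9-en-1-yl]-2-pentyloxolan-3-yl tetradecanoate
Conditions: 1-methyl-3,3-diphenyltetrahydro-1H,3H-pyrrolo[1,2-c][1,3,2]oxazaborole (0.2 equiv, the antipode giving 16), catecholborane (1.5 equiv), toluene, −78 °C; MeOH, then pH 7 buffer
Reagents that add atoms: none
Why: In this Corey–Bakshi–Shibata reduction the chosen enantiomer of the oxazaborolidine should deliver hydride to the face that gives the (1R) carbinol when the branched oxolanyl group acts as the large substituent, which is also the face favoured by the non-chelated 1,2-induction of the α-alkoxy centre (threo), and catecholborane at −78 °C spares the ester and the terminal alkene.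

**Compound list**
1 | (R)-5-oxooxolane-2-carboxylic acid | OC(=O)[C@H]1CCC(=O)O1 | starting material
2 | 1-bromotridecane | CCCCCCCCCCCCCBr | starting material
3 | tridecyllithium | [Li]CCCCCCCCCCCCC | intermediate
4 | lithium (R)-5-oxooxolane-2-carboxylate | [Li+].[O-]C(=O)[C@H]1CCC(=O)O1 | intermediate
5 | (R)-2-hydroxy-5-oxooctadecanoic acid | OC(=O)[C@H](O)CCC(=O)CCCCCCCCCCCCC | intermediate
6 | hexanal | CCCCCC=O | starting material
7 | (5R)-5-(3-oxohexadecyl)-2-pentyl-1,3-dioxolan-4-one (both C2 epimers) | CCCCCC1OC(=O)[C@@H](CCC(=O)CCCCCCCCCCCCC)O1 | intermediate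
8 | (5R)-2-pentyl-5-[(2Z)-3-(trimethylsilyloxy)hexadec-2-en-1-yl]-1,3-dioxolan-4-one | CCCCCC1OC(=O)[C@@H](C/C=C(\O[Si](C)(C)C)CCCCCCCCCCCCC)O1 | intermediate
9 | trimethylsilyl (2R,4S,5S)-5-pentyl-4-tetradecanoyloxolane-2-carboxylate | C[Si](C)(C)OC(=O)[C@H]1C[C@H](C(=O)CCCCCCCCCCCCC)[C@H](CCCCC)O1 | intermediate
10 | (2R,4S,5S)-5-pentyl-4-tetradecanoyloxolane-2-carboxylic acid | OC(=O)[C@H]1C[C@H](C(=O)CCCCCCCCCCCCC)[C@H](CCCCC)O1 | intermediate
11 | (2R,4S,5S)-5-pentyl-4-(tetradecanoyloxy)oxolane-2-carboxylic acid | OC(=O)[C@H]1C[C@H](OC(=O)CCCCCCCCCCCCC)[C@H](CCCCC)O1 | intermediate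
12 | 9-bromonon-1-ene | C=CCCCCCCCBr | starting material
13 | non-8-en-1-ylzinc bromide | C=CCCCCCCC[Zn]Br | intermediate
14 | (2R,4S,5S)-5-pentyl-4-(tetradecanoyloxy)oxolane-2-carbonyl chloride | ClC(=O)[C@H]1C[C@H](OC(=O)CCCCCCCCCCCCC)[C@H](CCCCC)O1 | intermediate
15 | (2S,3S,5R)-5-(dec-9-enoyl)-2-pentyloxolan-3-yl tetradecanoate | C=CCCCCCCCC(=O)[C@H]1C[C@H](OC(=O)CCCCCCCCCCCCC)[C@H](CCCCC)O1 | intermediate
16 | (2S,3S,5R)-5-[(1R)-1-hydroxydec-9-en-1-yl]-2-pentyloxolan-3-yl tetradecanoate | C=CCCCCCCC[C@@H](O)[C@H]1C[C@H](OC(=O)CCCCCCCCCCCCC)[C@H](CCCCC)O1 | target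

Total step count: 6. Longest linear sequence: 6 steps (from 1).

**Steps most likely to fail**

Step 3. The ketone may be silylated on the tridecyl side and consumed by intermolecular Mukaiyama addition, and the acyl-bearing centre may equilibrate to the trans isomer. The fallback sets out from 4 and returns at 10. The lactone carbonyl of 4 is attacked by lithium tridec-1-yn-1-ide F1 (from tridec-1-yne and n-BuLi, THF, −78 °C) to give (R)-2-hydroxy-5-oxooctadec-6-ynoic acid F2. Acetalisation with 6 as in step 2 gives (5R)-5-(3-oxohexadec-4-yn-1-yl)-2-pentyl-1,3-dioxolan-4-one F3. In this ynone only the ring-side methylene can be enolised, so the same Me3SiOTf/i-Pr2NEt closure (base kept limiting) should give (2R,4S,5S)-5-pentyl-4-(tetradec-2-ynoyl)oxolane-2-carboxylic acid F4. Hydrogenation (H2, 1 atm, Pd/C, EtOAc) then removes the temporary triple bond to give 10 before any other alkene is present.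

Step 4. The primary tridecyl group may migrate competitively (giving a tridecyl ester of a ring acid), and the slow oxidation may allow acid-promoted epimerisation next to the ketone. The fallback sets out from 4 and returns at 11. Methyllithium adds to 4 to give (R)-2-hydroxy-5-oxohexanoic acid F5, which is acetalised with 6 to (5R)-5-(3-oxobutyl)-2-pentyl-1,3-dioxolan-4-one F6. The closure of step 3 should give (2R,4S,5S)-4-acetyl-5-pentyloxolane-2-carboxylic acid F7, since the methyl-side enol could only close a seven-membered ring. Baeyer–Villiger oxidation with mCPBA, where a methyl group cannot compete with the ring carbon, gives (2R,4S,5S)-4-acetoxy-5-pentyloxolane-2-carboxylic acid F8. Methanolysis (K2CO3, MeOH, 0 °C) gives (2R,4S,5S)-4-hydroxy-5-pentyloxolane-2-carboxylic acid F9. Acylation with tetradecanoyl chloride (pyridine, DMAP cat., CH2Cl2; aqueous hydrolysis of the mixed anhydride) gives 11.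

Step 6. Facial selectivity of hydride delivery may be poor if coordination of boron to the ring oxygen erodes catalyst control. The fallback sets out from 14 and returns at 16. The acid chloride 14 is reduced with LiAlH(O-t-Bu)3 (THF, −78 °C) to (2S,3S,5R)-5-formyl-2-pentyloxolan-3-yl tetradecanoate F10. Non-8-en-1-ylmagnesium bromide F11 (from 12 and Mg, Et2O) is then added in the presence of MgBr2·OEt2 (CH2Cl2, −78 °C). Chelation of magnesium between the ring oxygen and the aldehyde oxygen should direct the alkyl group to the face that gives the (1R), threo carbinol 16, and the ester is spared at this temperature.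

**Further compounds**
F1 | step 3 | lithium tridec-1-yn-1-ide | [Li]C#CCCCCCCCCCCC
F2 | step 3 | (R)-2-hydroxy-5-oxooctadec-6-ynoic acid | OC(=O)[C@H](O)CCC(=O)C#CCCCCCCCCCCC
F3 | step 3 | (5R)-5-(3-oxohexadec-4-yn-1-yl)-2-pentyl-1,3-dioxolan-4-one | CCCCCC1OC(=O)[C@@H](CCC(=O)C#CCCCCCCCCCCC)O1
F4 | step 3 | (2R,4S,5S)-5-pentyl-4-(tetradec-2-ynoyl)oxolane-2-carboxylic acid | OC(=O)[C@H]1C[C@H](C(=O)C#CCCCCCCCCCCC)[C@H](CCCCC)O1
F5 | step 4 | (R)-2-hydroxy-5-oxohexanoic acid | OC(=O)[C@H](O)CCC(C)=O
F6 | step 4 | (5R)-5-(3-oxobutyl)-2-pentyl-1,3-dioxolan-4-one | CCCCCC1OC(=O)[C@@H](CCC(C)=O)O1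
F7 | step 4 | (2R,4S,5S)-4-acetyl-5-pentyloxolane-2-carboxylic acid | OC(=O)[C@H]1C[C@H](C(C)=O)[C@H](CCCCC)O1
F8 | step 4 | (2R,4S,5S)-4-acetoxy-5-pentyloxolane-2-carboxylic acid | OC(=O)[C@H]1C[C@H](OC(C)=O)[C@H](CCCCC)O1
F9 | step 4 | (2R,4S,5S)-4-hydroxy-5-pentyloxolane-2-carboxylic acid | OC(=O)[C@H]1C[C@H](O)[C@H](CCCCC)O1
F10 | step 6 | (2S,3S,5R)-5-formyl-2-pentyloxolan-3-yl tetradecanoate | O=C[C@H]1C[C@H](OC(=O)CCCCCCCCCCCCC)[C@H](CCCCC)O1
F11 | step 6 | non-8-en-1-ylmagnesium bromide | C=CCCCCCCC[Mg]Br
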